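**Retrosynthetic overview**
1. The C12=C13 bond comes from an E-selective Wittig olefination of a 13,14,15,16-tetranorlabdan-12-al with the maleimide/PPh3 ylide. The 7β-OAc comes from the 8(17)-ene by allylic oxidation, oxidation and 1,2-reduction. The 2α-Cl comes from a C2 ketone by α-face hydride delivery and Appel inversion.
2. Key disconnection: open C9–C10 of ring B and re-close C2–C10. This turns the 2-oxo-8(17)-ene trans-decalin into a 1-hydroxybicyclo[3.1.0]hexane (five-membered ring C2-C3-C4-C5-C10 bridged by C1) that carries an (E)-trisubstituted alkene chain on C5.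
3. Enabling feature: the chlorine-bearing C2 is β to quaternary C10 through C1, so a C2 carbonyl and a C10 radical are the two ends of the internal cyclopropanol bond. C10 also lies 1,6 to C9 of the C8(CH3)=C9 alkene, and the C8 methyl (C17) is the future methylidene.
4. Ring order: purchased cyclopentane ring, then the cyclopropane (C1), then ring A (one-carbon expansion) and ring B (6-endo closure) in one operation, with the imide ring attached last.
5. C5 is set by copper-catalysed asymmetric conjugate addition to 2,4,4-trimethylcyclopent-2-enone. It is the only stereocentre that survives into the key step, and it controls C10 and C9.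

Key step: step 7

Remark: labdane numbering is used. Ring A = C1, C2, C3, C4, C5, C10; ring B = C5 to C10; C17 = methylidene carbon on C8; C18/C19 = methyls on C4; C20 = methyl on C10; C11/C12 = side chain; C13 to C16 = imide carbons; β = the face of C20.
Assumption: useful induction by the CuBr/ferrocenyl diphosphine catalyst carries over to the trimethylcyclopentenone from 2-methylcyclopent-2-enone, with the face chosen by the ligand enantiomer; both mirror-image ligands are commercial.

Step 1
Reactants: 1 4-(tert-butyldimethylsilyloxy)but-1-yne; 2 oxirane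
Product: 5 (E)-6-(tert-butyldimethylsilyloxy)-4-methylhex-3-en-1-ol, via alkenylalane 3 (not isolated), via lithium alanate 4 (not isolated)
Conditions: Me3Al, Cp2ZrCl2 (20 mol %), CH2Cl2, 0 °C to rt; volatiles removed; n-BuLi, hexane/THF, −78 °C; oxirane, −78 °C to rt; aqueous work-up
Reagents that add atoms: trimethylaluminium C[Al](C)C
Why: Negishi carboalumination adds methyl and aluminium syn across the terminal alkyne with methyl on the internal carbon, and the derived alanate opens oxirane with retention of the alkene geometry, so the E-trisubstituted alkene that later dictates C9 is fixed here.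

Step 2
Reactants: 5 (E)-6-(tert-butyldimethylsilyloxy)-4-methylhex-3-en-1-ol
Product: 6 (E)-1-(tert-butyldimethylsilyloxy)-6-(tert-butyldiphenylsilyloxy)-3-methylhex-3-ene
Conditions: TBDPSCl, imidazole, DMF, rt
Reagents that add atoms: tert-butyl(chloro)diphenylsilane CC(C)(C)[Si](Cl)(c1ccccc1)c1ccccc1
Why: Imidazole-promoted silylation of the only free hydroxyl group installs an ether that is more hindered and more acid-stable than the TBS ether at the other terminus.

Step 3
Reactants: 6 (E)-1-(tert-butyldimethylsilyloxy)-6-(tert-butyldiphenylsilyloxy)-3-methylhex-3-ene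
Product: 7 (E)-1-bromo-6-(tert-butyldiphenylsilyloxy)-3-methylhex-3-ene
Conditions: Ph3PBr2 (1.1 equiv), CH2Cl2, 0 °C
Reagents that add atoms: dibromotriphenylphosphorane BrP(Br)(c1ccccc1)(c1ccccc1)c1ccccc1
Why: Direct silyl ether to bromide exchange with Ph3PBr2 (Appel-type SN2 at the primary carbon after bromophosphonium attack on oxygen) should take the less hindered TBS ether and leave the bulkier TBDPS ether and the alkene.

Step 4
Reactants: 8 2,4,4-trimethylcyclopentanone (racemic)
Product: 9 2,4,4-trimethylcyclopent-2-en-1-one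
Conditions: 2-iodoxybenzoic acid (IBX), DMSO, 70 °C
Reagents that add atoms: none
Why: IBX dehydrogenation of the ketone can only place the double bond between ring positions 2 and 3 (future C10 and C5) because the other α-carbon adjoins the quaternary carbon.

Step 5
Reactants: 7 (E)-1-bromo-6-(tert-butyldiphenylsilyloxy)-3-methylhex-3-ene; 9 2,4,4-trimethylcyclopent-2-en-1-one
Product: 12 (S)-{3-[(E)-6-(tert-butyldiphenylsilyloxy)-3-methylhex-3-en-1-yl]-2,4,4-trimethylcyclopent-1-en-1-yl}oxytrimethylsilane, via Grignard reagent 10 (not isolated), via magnesium enolate 11 (not isolated)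
Conditions: Mg, Et2O, reflux; CuBr·SMe2 (5 mol %), 1-[2-(dicyclohexylphosphino)ferrocenyl]ethyldiphenylphosphine (6 mol %, Josiphos-type diastereomer, as the enantiomer selected for (S)-12), 9, t-BuOMe, −78 °C; TMSCl, DMPU, −78 to 0 °C
Reagents that add atoms: chlorotrimethylsilane C[Si](C)(C)Cl
Why: Copper-catalysed asymmetric conjugate addition of a Grignard reagent to an α-methylcyclopentenone sets C5 under ligand control, and O-silylation of the regiodefined magnesium enolate fixes the tetrasubstituted C2=C10 silyl enol ether that direct enolisation would not give cleanly.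

Step 6
Reactants: 12 silyl enol ether
Product: 14 (1R,4S,5R)-4-[(E)-6-(tert-butyldiphenylsilyloxy)-3-methylhex-3-en-1-yl]-3,3,5-trimethylbicyclo[3.1.0]hexan-1-ol, via TMS cyclopropyl ether 13 (not isolated)
Conditions: Et2Zn (0.7 equiv), CH2I2 (1.4 equiv), CH2Cl2, −10 °C; aqueous NH4Cl; crude in MeOH, citric acid (10 mol %), 0 °C
Reagents that add atoms: diiodomethane ICI
Why: Simmons–Smith cyclopropanation (Furukawa variant) is fastest at the electron-rich silyl enol ether, so the isolated alkene should survive a limited charge of carbenoid; attack anti to the C5 chain is expected but immaterial because both new stereocentres are erased in step 7, and mild methanolysis then frees the cyclopropanol.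

Step 7
Reactants: 14 cyclopropanol
Product: 17 12-(tert-butyldiphenylsilyloxy)-13,14,15,16-tetranorlabd-8(17)-en-2-one (5α-H 9α-H 10β-CH3; 4aS,8S,8aS as the octahydronaphthalen-2-one), via ring-expanded C10 radical 15 (not isolated), via bicyclic C8 radical 16 (not isolated)
Conditions: Mn(OAc)3·2H2O (2.2 equiv), Cu(OAc)2·H2O (20 mol %), degassed AcOH, 25 °C, slow addition of 14 (final 5 mM)
Reagents that add atoms: none
Why: One-electron oxidation of the manganese cyclopropoxide cleaves the internal C2–C10 bond, so the five-membered ring C2-C3-C4-C5-C10 becomes six-membered ring A with the carbonyl at C2 and a tertiary radical at C10 (15); this radical adds to C9 of the side-chain alkene to give 16, which Cu(OAc)2 oxidises through an alkylcopper species that loses a C17 hydrogen to give the 8(17)-methylidene, the monovalent copper being reoxidised by Mn(OAc)3. The closest known reaction types are the oxidative ring expansion–cyclisation of 1-hydroxy- or 1-siloxybicyclo[n.1.0]alkanes bearing a pendant alkene with FeCl3 or trivalent manganese, and Mn(OAc)3/Cu(OAc)2 oxidative radical polyene cyclisations that end in exocyclic methylenes. Ring A arises by β-scission (one-carbon ring expansion, C1 ending between C2 and C10) and ring B by a 6-endo-trig radical closure. C10 and C9 are controlled by C5 through a chair-like transition state with the C5 chain equatorial on ring A, the arrangement of the second ring closure in radical polyene cyclisations that give trans-decalins; it puts C20 axial (β) and anti to H-5, while the E alkene geometry puts C11 equatorial (9β). The step needs cleavage of the internal rather than the external cyclopropane bond (secured by the C10 methyl, tertiary versus primary radical), 6-endo rather than 5-exo closure (secured by the C8 methyl), ring closure before oxidation of 15 (secured by low copper concentration and dilution), and elimination toward C17 (secured by the preference of the copper-mediated elimination for the least hindered hydrogen). Both cyclopropane diastereomers of 14 converge on the same radical 15.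

Step 8
Reactants: 17 decalone
Product: 18 12-(tert-butyldiphenylsilyloxy)-13,14,15,16-tetranorlabd-8(17)-en-2β-ol (axial OH)
Conditions: NaBH4, MeOH/THF, −20 °C
Reagents that add atoms: none
Why: Hydride reduction of the C2 ketone occurs from the open α face because the axial C20 and C4β methyl groups screen the β face, which gives the axial 2β-alcohol.

Step 9
Reactants: 18 2β-alcohol
Product: 19 2α-chloro-12-(tert-butyldiphenylsilyloxy)-13,14,15,16-tetranorlabd-8(17)-ene
Conditions: PPh3, CCl4, toluene, 80 °C
Reagents that add atoms: tetrachloromethane ClC(Cl)(Cl)Cl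
Why: In the Appel reaction chloride displaces the axial oxyphosphonium group from the unhindered α face with SN2 inversion, which gives the equatorial 2α-chloride.

Step 10
Reactants: 19 2α-chloride
Product: 20 2α-chloro-12-(tert-butyldiphenylsilyloxy)-13,14,15,16-tetranorlabd-8(17)-en-7α-ol
Conditions: SeO2 (30 mol %), t-BuOOH, CH2Cl2, rt
Reagents that add atoms: tert-butyl hydroperoxide CC(C)(C)OO; selenium dioxide O=[Se]=O
Why: Riley allylic oxidation (ene reaction at C17, then [2,3]-sigmatropic shift) functionalises the secondary allylic C7 position and delivers oxygen axially on the α face, as is usual for labd-8(17)-enes.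

Step 11
Reactants: 20 7α-alcohol
Product: 21 2α-chloro-12-(tert-butyldiphenylsilyloxy)-13,14,15,16-tetranorlabd-8(17)-en-7-one
Conditions: Dess–Martin periodinane, CH2Cl2, 0 °C; used at once
Reagents that add atoms: none
Why: Dess–Martin oxidation under near-neutral conditions gives the α-methylidene ketone without moving the double bond into the ring.

Step 12
Reactants: 21 enone
Product: 22 2α-chloro-12-(tert-butyldiphenylsilyloxy)-13,14,15,16-tetranorlabd-8(17)-en-7β-ol
Conditions: NaBH4, CeCl3·7H2O, MeOH, −78 °C
Reagents that add atoms: none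
Why: Luche reduction is 1,2-selective and the small hydride attacks C7 axially from the α face, which gives the equatorial 7β-alcohol.

Step 13
Reactants: 22 7β-alcohol
Product: 23 7β-acetoxy-2α-chloro-12-(tert-butyldiphenylsilyloxy)-13,14,15,16-tetranorlabd-8(17)-ene
Conditions: Ac2O, pyridine, 4-(dimethylamino)pyridine (5 mol %), rt
Reagents that add atoms: acetic anhydride CC(=O)OC(C)=O
Why: Nucleophile-catalysed acetylation of the only free hydroxyl group proceeds with retention at C7.

Step 14
Reactants: 23 silyl ether
Product: 24 7β-acetoxy-2α-chloro-13,14,15,16-tetranorlabd-8(17)-en-12-ol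
Conditions: HF·pyridine, THF/pyridine, 0 °C to rt
Reagents that add atoms: none
Why: Buffered fluoride cleavage of the silyl ether leaves the acetate, the secondary chloride and the alkene untouched.

Step 15
Reactants: 24 primary alcohol
Product: 25 7β-acetoxy-2α-chloro-13,14,15,16-tetranorlabd-8(17)-en-12-al
Conditions: Dess–Martin periodinane, CH2Cl2, 0 °C to rt
Reagents that add atoms: none
Why: Dess–Martin oxidation stops at the aldehyde, whose α-carbon (C11) is not stereogenic, so nothing can epimerise.

Step 16
Reactants: 26 maleimide; 27 triphenylphosphine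
Product: 28 3-(triphenyl-λ5-phosphanylidene)pyrrolidine-2,5-dione
Conditions: acetone, reflux; filtration
Reagents that add atoms: none
Why: Conjugate addition of the phosphine to maleimide followed by proton transfer gives the crystalline carbonyl-stabilised ylide.

Step 17
Reactants: 25 aldehyde; 28 ylide
Product: 29 target, 7β-acetoxy-2α-chlorolabda-8(17),12E-diene-15,16-dicarboximide
Conditions: toluene, 70 °C
Reagents that add atoms: none
Why: The Wittig reaction of the carbonyl-stabilised ylide is E-selective, which puts C11 trans to the C16 carbonyl, and it tolerates the free NH, the acetate and the chloride.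

**Compound list**
1 | 4-(tert-butyldimethylsilyloxy)but-1-yne | C#CCCO[Si](C)(C)C(C)(C)C | starting material
2 | oxirane | C1CO1 | starting material
3 | (E)-[4-(tert-butyldimethylsilyloxy)-2-methylbut-1-en-1-yl]dimethylalane | C[Al](C)/C=C(\C)CCO[Si](C)(C)C(C)(C)C | intermediate
4 | lithium (E)-butyl[4-(tert-butyldimethylsilyloxy)-2-methylbut-1-en-1-yl]dimethylalanate | [Li+].CCCC[Al-](C)(C)/C=C(\C)CCO[Si](C)(C)C(C)(C)C | intermediate
5 | (E)-6-(tert-butyldimethylsilyloxy)-4-methylhex-3-en-1-ol | OCC/C=C(\C)CCO[Si](C)(C)C(C)(C)C | intermediate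
6 | (E)-1-(tert-butyldimethylsilyloxy)-6-(tert-butyldiphenylsilyloxy)-3-methylhex-3-ene | CC(C)(C)[Si](C)(C)OCC/C(C)=C/CCO[Si](C(C)(C)C)(c1ccccc1)c1ccccc1 | intermediate
7 | (E)-1-bromo-6-(tert-butyldiphenylsilyloxy)-3-methylhex-3-ene | BrCC/C(C)=C/CCO[Si](C(C)(C)C)(c1ccccc1)c1ccccc1 | intermediate
8 | 2,4,4-trimethylcyclopentanone (racemic) | CC1CC(C)(C)CC1=O | starting material
9 | 2,4,4-trimethylcyclopent-2-en-1-one | CC1=CC(C)(C)CC1=O | intermediate
10 | (E)-[6-(tert-butyldiphenylsilyloxy)-3-methylhex-3-en-1-yl]magnesium bromide | Br[Mg]CC/C(C)=C/CCO[Si](C(C)(C)C)(c1ccccc1)c1ccccc1 | intermediate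
11 | bromomagnesium (S)-enolate of the conjugate adduct | CC1=C(O[Mg]Br)CC(C)(C)[C@@H]1CC/C(C)=C/CCO[Si](C(C)(C)C)(c1ccccc1)c1ccccc1 | intermediate
12 | (S)-trimethylsilyl enol ether (C2=C10) | CC1=C(O[Si](C)(C)C)CC(C)(C)[C@@H]1CC/C(C)=C/CCO[Si](C(C)(C)C)(c1ccccc1)c1ccccc1 | intermediate
13 | (1R,4S,5R)-1-trimethylsilyloxybicyclo[3.1.0]hexane, CH2 anti to the chain | C[Si](C)(C)O[C@]12CC(C)(C)[C@H](CC/C(C)=C/CCO[Si](C(C)(C)C)(c3ccccc3)c3ccccc3)[C@@]1(C)C2 | intermediate
14 | (1R,4S,5R)-4-[(E)-6-(tert-butyldiphenylsilyloxy)-3-methylhex-3-en-1-yl]-3,3,5-trimethylbicyclo[3.1.0]hexan-1-ol | O[C@]12CC(C)(C)[C@H](CC/C(C)=C/CCO[Si](C(C)(C)C)(c3ccccc3)c3ccccc3)[C@@]1(C)C2 | intermediate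
15 | ring-expanded 3-oxocyclohexyl (C10) radical | C[C]1CC(=O)CC(C)(C)[C@@H]1CC/C(C)=C/CCO[Si](C(C)(C)C)(c1ccccc1)c1ccccc1 | intermediate
16 | trans-decalin C8 radical | C[C]1CC[C@H]2C(C)(C)CC(=O)C[C@]2(C)[C@H]1CCO[Si](C(C)(C)C)(c1ccccc1)c1ccccc1 | intermediate
17 | 12-(tert-butyldiphenylsilyloxy)-13,14,15,16-tetranorlabd-8(17)-en-2-one | C=C1CC[C@H]2C(C)(C)CC(=O)C[C@]2(C)[C@H]1CCO[Si](C(C)(C)C)(c1ccccc1)c1ccccc1 | intermediate
18 | the 2β-ol of 17 | C=C1CC[C@H]2C(C)(C)C[C@@H](O)C[C@]2(C)[C@H]1CCO[Si](C(C)(C)C)(c1ccccc1)c1ccccc1 | intermediate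
19 | 2α-chloro-12-(tert-butyldiphenylsilyloxy)-13,14,15,16-tetranorlabd-8(17)-ene | C=C1CC[C@H]2C(C)(C)C[C@H](Cl)C[C@]2(C)[C@H]1CCO[Si](C(C)(C)C)(c1ccccc1)c1ccccc1 | intermediate
20 | the 7α-ol of 19 | C=C1[C@H](O)C[C@H]2C(C)(C)C[C@H](Cl)C[C@]2(C)[C@H]1CCO[Si](C(C)(C)C)(c1ccccc1)c1ccccc1 | intermediate
21 | the 8(17)-en-7-one | C=C1C(=O)C[C@H]2C(C)(C)C[C@H](Cl)C[C@]2(C)[C@H]1CCO[Si](C(C)(C)C)(c1ccccc1)c1ccccc1 | intermediate
22 | the 7β-ol | C=C1[C@@H](O)C[C@H]2C(C)(C)C[C@H](Cl)C[C@]2(C)[C@H]1CCO[Si](C(C)(C)C)(c1ccccc1)c1ccccc1 | intermediate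
23 | the 7β-acetate | C=C1[C@@H](OC(C)=O)C[C@H]2C(C)(C)C[C@H](Cl)C[C@]2(C)[C@H]1CCO[Si](C(C)(C)C)(c1ccccc1)c1ccccc1 | intermediate
24 | 7β-acetoxy-2α-chloro-13,14,15,16-tetranorlabd-8(17)-en-12-ol | C=C1[C@@H](OC(C)=O)C[C@H]2C(C)(C)C[C@H](Cl)C[C@]2(C)[C@H]1CCO | intermediate
25 | 7β-acetoxy-2α-chloro-13,14,15,16-tetranorlabd-8(17)-en-12-al | C=C1[C@@H](OC(C)=O)C[C@H]2C(C)(C)C[C@H](Cl)C[C@]2(C)[C@H]1CC=O | intermediate
26 | maleimide | O=C1C=CC(=O)N1 | starting material
27 | triphenylphosphine | c1ccc(cc1)P(c1ccccc1)c1ccccc1 | starting material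
28 | 3-(triphenyl-λ5-phosphanylidene)pyrrolidine-2,5-dione | O=C1CC(=P(c2ccccc2)(c2ccccc2)c2ccccc2)C(=O)N1 | intermediate
29 | CNP0220384.1 | C=C1[C@@H](OC(C)=O)C[C@H]2C(C)(C)C[C@H](Cl)C[C@]2(C)[C@H]1C/C=C1\CC(=O)NC1=O | target

Total step count: 17. Longest linear sequence: 15 (steps 1–3, 5–15, 17).

**Steps most likely to fail**

Step 7. Radical 15 may be oxidised before it closes ring B, facial control in the closure may be incomplete, or regiocontrol may be lost in the copper-mediated elimination. The fallback sets out from 14 and returns at 17, and it separates ring construction from alkene formation. FeCl3 in DMF at 0 °C brings about the same ring expansion and 6-endo closure. It ends the sequence by chlorine-atom transfer to the C8 radical from the α face, which is open because C20 screens the β face. The product is 8α-chloro-12-(tert-butyldiphenylsilyloxy)-13,14,15,16-tetranorlabdan-2-one F1. Its equatorial C–Cl bond has no antiperiplanar ring hydrogen, so E2 elimination with KOtBu in THF can only take a C17 hydrogen and gives 17.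

Step 5. The 1,4-addition at the neopentyl β-carbon of the α-methyl enone may be sluggish with competing 1,2-addition, or enantioselectivity may erode. The fallback sets out from 10 and returns at 12, and it introduces the methyl group after the C–C bond. Reagent 10 is added under the same copper/ferrocenyl diphosphine catalysis, with the ligand enantiomer chosen for the required face, to commercial 4,4-dimethylcyclopent-2-en-1-one (CC1(C)CC(=O)C=C1), a less hindered acceptor. The resulting bromomagnesium (R)-3-[(E)-6-(tert-butyldiphenylsilyloxy)-3-methylhex-3-en-1-yl]-4,4-dimethylcyclopent-1-en-1-olate F2 is methylated with MeI/DMPU. This gives (2R,3R)-3-[(E)-6-(tert-butyldiphenylsilyloxy)-3-methylhex-3-en-1-yl]-2,4,4-trimethylcyclopentanone F3. Thermodynamic silylation (TMSCl, NaI, Et3N, MeCN) then gives the more substituted enol ether 12.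

Step 9. E2 loss of the axial oxyphosphonium group toward C1 or C3 may compete, driven by relief of the two syn-axial methyl interactions. The fallback sets out from 17 and returns at 19. It uses retention at an equatorial leaving group, which has no antiperiplanar hydrogen. SmI2/H2O/Et3N in THF reduces 17 to the thermodynamic equatorial alcohol 12-(tert-butyldiphenylsilyloxy)-13,14,15,16-tetranorlabd-8(17)-en-2α-ol F4. SOCl2 in CH2Cl2 converts it into the 2α-chlorosulfite F5. Catalytic TiCl4 (10 mol %) at 0 °C then collapses F5 with front-side chloride delivery (stereoretentive chlorination of cyclic alcohols) to 19.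

**Further compounds**
F1 | step 7 | 8α-chloro-12-(tert-butyldiphenylsilyloxy)-13,14,15,16-tetranorlabdan-2-one | C[C@@]1(Cl)CC[C@H]2C(C)(C)CC(=O)C[C@]2(C)[C@H]1CCO[Si](C(C)(C)C)(c1ccccc1)c1ccccc1
F2 | step 5 | bromomagnesium (R)-3-[(E)-6-(tert-butyldiphenylsilyloxy)-3-methylhex-3-en-1-yl]-4,4-dimethylcyclopent-1-en-1-olate | Br[Mg]OC1=C[C@@H](CC/C(C)=C/CCO[Si](C(C)(C)C)(c2ccccc2)c2ccccc2)C(C)(C)C1
F3 | step 5 | (2R,3R)-3-[(E)-6-(tert-butyldiphenylsilyloxy)-3-methylhex-3-en-1-yl]-2,4,4-trimethylcyclopentanone | O=C1CC(C)(C)[C@H](CC/C(C)=C/CCO[Si](C(C)(C)C)(c2ccccc2)c2ccccc2)[C@H]1C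
F4 | step 9 | 12-(tert-butyldiphenylsilyloxy)-13,14,15,16-tetranorlabd-8(17)-en-2α-ol | C=C1CC[C@H]2C(C)(C)C[C@H](O)C[C@]2(C)[C@H]1CCO[Si](C(C)(C)C)(c1ccccc1)c1ccccc1
F5 | step 9 | 2α-chlorosulfite of F4 | C=C1CC[C@H]2C(C)(C)C[C@H](OS(=O)Cl)C[C@]2(C)[C@H]1CCO[Si](C(C)(C)C)(c1ccccc1)c1ccccc1
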